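3 questions stood, and I wanted one rule to answer them.

| flask | starting material | partner | remark | time |
|---|---|---|---|---|
| Sunday's | 1 M | 2 equiv | run made earlier |  |
| Wednesday's | 0.50 M | 3 equiv | run made earlier |  |
| flask | 1.0 M | 3.00 equiv |  | 10 min |

- Sunday's (time / min: single product / %, starting material / %): 0.667: 63.2, 32.2; 2.00: 78.3, 15.5; 4.00: 81.3, 11.7; 6.00: 81.1, 11.0; 8.00: 81.2, 11.2
- Wednesday's (time / min: single product / %, starting material / %): 0.667: 55.4, 38.5; 1.33: 67.3, 24.2; 2.50: 72.5, 15.1; 4.00: 74.0, 13.4; 8.00: 74.8, 12.0

(each reading ± 0.3 percentage points)

- equivalents of partner to starting material, everything else as given, that leave most single product at 10 min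
- the amount of single product then, in percent of the starting material charged
- the amount of single product with the amounts as given

- a reading or a percentage of single product counts all its forms, free or not

Both runs stopped with starting material left, so I first read an equilibrium. But material was missing too, 7.60% of the charge in Sunday's run, and an equilibrium gave that no place. So I tried a partner that also dies by itself, the limiting reagent at each plateau. The logarithm of charged over remaining starting material, which I called folds, then counts partner-time: 2.19 folds in Sunday's run. A side loss that also runs on partner should grow with folds. I named the missing fraction per fold the toll, 3.47% of the charge per fold. Letting each missing fraction take one extra partner, I booked the rest of the charge as 0.473 equiv wasted per fold. That extra partner was a guess, but a cheap one, since the toll is far smaller than the waste.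

One run proves little. Wednesday's run, at half the concentration, should double both, and it gave 0.938 equiv and 6.23%, twice and twice.

The flask had Sunday's concentration, so I carried over Sunday's toll and waste. Another fold gains the remaining fraction and costs the toll, so single product should peak where the two are equal. That gave me 2.67 equiv and 84.9%. At 3.00 equiv the budget allowed 3.98 folds, leaving 1.88% starting material, less than the toll, so I expected 84.3%. Time I dropped in my estimate: Sunday's readings stood still from 6.00 min, before 10 min.

The forecast said 2.5 equiv, 81.7% and 81%, adding: “The optimum is very flat”. The flask gave 2.67 equiv, 85.0% and 84.4%.

    starting material + partner → single product (k = 0.0231 M⁻¹ s⁻¹)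
    partner + single product → double product (k = 0.00986 M⁻¹ s⁻¹)
    partner → decomposed reagent (k = 0.0109 s⁻¹)
    crystals ⇌ single product, rate k4*(cs4 - [single product]) while solid is left; crystals form when [single product] > cs4 (solubility = 36.0 mM, k = 2.08 s⁻¹)
    partner + single product → over-reaction product (k = 0.00972 M⁻¹ s⁻¹)

At the best equivalents starting material stood at 3.45%, against a toll of 3.47%. A neighbouring flask, the same but with 1.20 equiv of partner, kept 34% starting material, which is 1.07 folds; the toll then leaves 62.1% single product, and that neighbouring flask held 62.2%.

The runs are simulated with constants of no real substance, noise included.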